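**Assumption:** configurations are read from the given SMILES as 2S (flavan carbon), 8S (aryl-bearing furan carbon), 9R (carbinol carbon) and 9aS (quaternary ring-fusion carbon) in furo[2,3-h]chromene numbering. The 8-aryl group is anti to ring A and syn to the 9-hydroxyl.

**Retrosynthetic overview**
1. Last bond: the aryl-oxygen to ring-carbon C–O bond of ring A (chromanone), made by oxidative dearomatisation of a furo-fused flavan phenol. Ring C becomes the dienone and the quaternary carbon is fixed by the neighbouring carbinol carbon.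
2. The free 2'-hydroxyl needed for that step comes from a 2,4,6-trimethoxybenzoyl group by chelation-controlled mono-demethylation.
3. Ring B (dihydrofuran: one C–C bond, one C–O bond, two stereocentres) comes from a new catalytic asymmetric interrupted Feist–Bénary annulation of (2S)-5,7-dihydroxy-4'-methoxyflavan with a racemic β-chloro-1,2-diketone.
4. The flavan (ring D) comes from phloroglucinol and an aryl vinyl ketone, then asymmetric transfer hydrogenation and Mitsunobu C–O closure. The chloro-diketone comes from 1,3,5-trimethoxybenzene, dichloroacetyl chloride and 4-methoxybenzaldehyde.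
5. Ring order: D, then B, then A together with the dearomatised ring C.

**Route**

Step 1
Reactants: 1 1,3,5-trimethoxybenzene; 2 dichloroacetyl chloride
Product: 3 2,2-dichloro-1-(2,4,6-trimethoxyphenyl)ethan-1-one
Conditions: AlCl3 (1.1 equiv), CH2Cl2, 0 °C
Reagents that add atoms: none
Why: Friedel–Crafts acylation of a threefold-symmetric, strongly activated arene gives a single regioisomer, the new ketone deactivates the ring against a second acylation, and the low temperature avoids ortho-demethylation.

Step 2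
Reactants: 3 2,2-dichloro-1-(2,4,6-trimethoxyphenyl)ethan-1-one; 4 4-methoxybenzaldehyde
Product: 6 3-chloro-3-(4-methoxyphenyl)-1-(2,4,6-trimethoxyphenyl)propane-1,2-dione, via chloro-epoxide 5 (not isolated)
Conditions: LiN(SiMe3)2 (1.05 equiv), THF, −78 °C; then 4; warm to 20 °C
Reagents that add atoms: none
Why: Darzens condensation of the dichloro-enolate gives the α-chloro epoxide, which opens through the 4-methoxybenzyl cation/chloride ion pair (α-chloro-epoxide to α-chloro-ketone rearrangement) to the β-chloro-1,2-diketone; its chloride-bearing carbon is racemic and enolisable, which step 6 exploits.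

Step 3
Reactants: 7 phloroglucinol (3 equiv); 8 3-chloro-1-(4-methoxyphenyl)propan-1-one
Product: 10 1-(4-methoxyphenyl)-3-(2,4,6-trihydroxyphenyl)propan-1-one, via aryl vinyl ketone 9 (not isolated)
Conditions: NaHCO3 (1.2 equiv), H2O/EtOH, 50 °C
Reagents that add atoms: none
Why: base-induced loss of HCl gives the enone, and C-selective Michael addition (Friedel–Crafts-type conjugate addition) of the phloroglucinol anion, whose three ring positions are equivalent, gives one mono-adduct while the excess triol suppresses double alkylation.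

Step 4
Reactants: 10 1-(4-methoxyphenyl)-3-(2,4,6-trihydroxyphenyl)propan-1-one
Product: 11 2-[(3R)-3-hydroxy-3-(4-methoxyphenyl)propyl]benzene-1,3,5-triol
Conditions: RuCl[(R,R)-TsDPEN](p-cymene) (1 mol %), HCO2Na (5 equiv), H2O/MeOH, 40 °C
Reagents that add atoms: none
Why: Noyori asymmetric transfer hydrogenation of the aryl ketone (open form of the ketone/hemiketal equilibrium) by the (R,R)-catalyst gives the (R)-carbinol, and the neutral formate medium keeps the 4-methoxybenzylic alcohol from ionising.

Step 5
Reactants: 11 2-[(3R)-3-hydroxy-3-(4-methoxyphenyl)propyl]benzene-1,3,5-triol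
Product: 12 (2S)-2-(4-methoxyphenyl)chromane-5,7-diol
Conditions: PPh3, DIAD (betaine pre-formed), THF, 0 °C
Reagents that add atoms: none
Why: intramolecular Mitsunobu etherification, in which either of the two equivalent ortho-hydroxyls displaces the activated carbinol oxygen in a six-membered SN2 closure with inversion, converts the (R)-alcohol into the (2S)-flavan.

Step 6
Reactants: 12 (2S)-2-(4-methoxyphenyl)chromane-5,7-diol (1.2 equiv); 6 3-chloro-3-(4-methoxyphenyl)-1-(2,4,6-trimethoxyphenyl)propane-1,2-dione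
Product: 14 [(2S,8S,9S)-5,9-dihydroxy-2,8-bis(4-methoxyphenyl)-3,4,8,9-tetrahydro-2H-furo[2,3-h]chromen-9-yl](2,4,6-trimethoxyphenyl)methanone, via C8 aldol chlorohydrin 13 (not isolated)
Conditions: quinine squaramide 3-{[3,5-bis(trifluoromethyl)phenyl]amino}-4-{[(8α,9S)-6'-methoxycinchonan-9-yl]amino}cyclobut-3-ene-1,2-dione (10 mol %), NaHCO3 (2 equiv), THF, −20 → 20 °C
Reagents that add atoms: none
Why: Proposed new method: a catalytic asymmetric interrupted Feist–Bénary annulation of a phenol, in which the squaramide NH groups bind the 1,2-dicarbonyl of 6 and the quinuclidine nitrogen hydrogen-bonds the flavan hydroxyls, so that flavan C8 (para to the 5-hydroxyl, flanked by only one free hydroxyl, the position used in natural 4→8 flavan couplings) adds to the C2 ketone of 6 (the C1 ketone is shielded by two ortho-methoxy groups) in the enantio-determining aldol-type Friedel–Crafts step, with both chloride epimers of 6 funnelled through its enol (dynamic kinetic resolution), after which the 7-phenoxide, the only oxygen that can reach, displaces the 4-methoxybenzylic chloride to give the dihydrofuran bearing the aryl group anti to the bulky aroyl group, that centre being correctable by reversible benzylic ionisation; the closest known reaction types are the cinchona-catalysed interrupted Feist–Bénary reaction of cyclic 1,3-diketones with β-substituted bromopyruvates and the squaramide-catalysed Friedel–Crafts hydroxyalkylation of phenols with activated ketones.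

Step 7
Reactants: 14 [(2S,8S,9S)-5,9-dihydroxy-2,8-bis(4-methoxyphenyl)-3,4,8,9-tetrahydro-2H-furo[2,3-h]chromen-9-yl](2,4,6-trimethoxyphenyl)methanone
Product: 15 [(2S,8S,9S)-5,9-dihydroxy-2,8-bis(4-methoxyphenyl)-3,4,8,9-tetrahydro-2H-furo[2,3-h]chromen-9-yl](2-hydroxy-4,6-dimethoxyphenyl)methanone
Conditions: MgI2·OEt2 (3 equiv), toluene/Et2O, 50 °C; aqueous work-up
Reagents that add atoms: none
Why: chelation-controlled ortho-demethylation, in which magnesium bridges the ketone oxygen and one of the two equivalent ortho-methoxy groups and iodide removes that methyl by SN2, leaves the other methyl ethers (no chelating carbonyl) untouched and holds the tertiary alcohol as its magnesium alkoxide.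

Step 8
Reactants: 15 [(2S,8S,9S)-5,9-dihydroxy-2,8-bis(4-methoxyphenyl)-3,4,8,9-tetrahydro-2H-furo[2,3-h]chromen-9-yl](2-hydroxy-4,6-dimethoxyphenyl)methanone
Product: 16 CNP0251458.2 (target)
Conditions: PhI(OAc)2 (1.05 equiv), CF3CH2OH, −20 → 0 °C
Reagents that add atoms: none
Why: oxidative phenol dearomatisation (para-etherification by a trivalent iodine reagent), in which the 5-hydroxyl binds iodine and the 2'-hydroxyl of the C9 aroyl group attacks the para carbon C9a through a six-membered transition state on the face that carries the aroyl group, forms ring A cis-fused to ring B, so the 9a configuration is dictated by C9 and the 5-oxygen becomes the dienone carbonyl.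

**Compound list**

1 | 1,3,5-trimethoxybenzene | COc1cc(OC)cc(OC)c1 | starting material
2 | dichloroacetyl chloride | ClC(Cl)C(Cl)=O | starting material
3 | 2,2-dichloro-1-(2,4,6-trimethoxyphenyl)ethan-1-one | COc1cc(OC)c(C(=O)C(Cl)Cl)c(OC)c1 | intermediate
4 | 4-methoxybenzaldehyde | COc1ccc(C=O)cc1 | starting material
5 | [2-chloro-3-(4-methoxyphenyl)oxiran-2-yl](2,4,6-trimethoxyphenyl)methanone (racemic, not isolated) | COc1ccc(C2OC2(Cl)C(=O)c2c(OC)cc(OC)cc2OC)cc1 | intermediate
6 | 3-chloro-3-(4-methoxyphenyl)-1-(2,4,6-trimethoxyphenyl)propane-1,2-dione (racemic, C3 labile) | COc1ccc(C(Cl)C(=O)C(=O)c2c(OC)cc(OC)cc2OC)cc1 | intermediate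
7 | phloroglucinol (benzene-1,3,5-triol) | Oc1cc(O)cc(O)c1 | starting material
8 | 3-chloro-1-(4-methoxyphenyl)propan-1-one | COc1ccc(C(=O)CCCl)cc1 | starting material
9 | 1-(4-methoxyphenyl)prop-2-en-1-one (not isolated) | COc1ccc(C(=O)C=C)cc1 | intermediate
10 | 1-(4-methoxyphenyl)-3-(2,4,6-trihydroxyphenyl)propan-1-one (in equilibrium with its cyclic hemiketal) | COc1ccc(C(=O)CCc2c(O)cc(O)cc2O)cc1 | intermediate
11 | 2-[(3R)-3-hydroxy-3-(4-methoxyphenyl)propyl]benzene-1,3,5-triol | COc1ccc([C@H](O)CCc2c(O)cc(O)cc2O)cc1 | intermediate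
12 | (2S)-2-(4-methoxyphenyl)chromane-5,7-diol [(2S)-5,7-dihydroxy-4'-methoxyflavan] | COc1ccc([C@@H]2CCc3c(O)cc(O)cc3O2)cc1 | intermediate
13 | (2R)-3-chloro-2-[(2S)-5,7-dihydroxy-2-(4-methoxyphenyl)chroman-8-yl]-2-hydroxy-3-(4-methoxyphenyl)-1-(2,4,6-trimethoxyphenyl)propan-1-one (C3 epimers, not isolated) | COc1ccc([C@@H]2CCc3c(O)cc(O)c(c3O2)[C@](O)(C(Cl)c2ccc(OC)cc2)C(=O)c2c(OC)cc(OC)cc2OC)cc1 | intermediate
14 | [(2S,8S,9S)-5,9-dihydroxy-2,8-bis(4-methoxyphenyl)-3,4,8,9-tetrahydro-2H-furo[2,3-h]chromen-9-yl](2,4,6-trimethoxyphenyl)methanone | COc1ccc([C@@H]2CCc3c(O)cc4O[C@@H](c5ccc(OC)cc5)[C@](O)(C(=O)c5c(OC)cc(OC)cc5OC)c4c3O2)cc1 | intermediate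
15 | [(2S,8S,9S)-5,9-dihydroxy-2,8-bis(4-methoxyphenyl)-3,4,8,9-tetrahydro-2H-furo[2,3-h]chromen-9-yl](2-hydroxy-4,6-dimethoxyphenyl)methanone | COc1ccc([C@@H]2CCc3c(O)cc4O[C@@H](c5ccc(OC)cc5)[C@](O)(C(=O)c5c(O)cc(OC)cc5OC)c4c3O2)cc1 | intermediate
16 | CNP0251458.2: the (2S,8S,9R,9aS) dienone in which the 2'-oxygen of the aroyl group of 15 is bonded to C9a (ring A a 5,7-dimethoxychroman-4-one, ring C a furo[2,3-h]chromen-5-one) | COc1ccc([C@@H]2CCC3=C(O2)[C@]24Oc5cc(OC)cc(OC)c5C(=O)[C@@]2(O)[C@H](c2ccc(OC)cc2)OC4=CC3=O)cc1 | target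

**Step count and risks**

Total steps: 8. Longest linear sequence: 6 steps (steps 3 to 8, from 7 and 8 to 16); the two-step branch to 6 joins at step 6.

Most likely to fail, step 6 (the proposed new step). The risks are attack at flavan C6 instead of C8 (or first alkylation at O5), low enantioselectivity, and loss of water from the tertiary alcohol to give the aromatic benzofuran. If the sense of induction is opposite, the quinidine-derived pseudo-enantiomer of the catalyst is used. The fallback uses known chemistry and sets out from 12 and 6. Williamson etherification with K2CO3 in acetone at the less hindered 7-hydroxyl gives (2S)-7-[1-(4-methoxyphenyl)-2,3-dioxo-3-(2,4,6-trimethoxyphenyl)propoxy]-2-(4-methoxyphenyl)chroman-5-ol F1. Continued stirring with K2CO3 closes ring B by intramolecular aldol-type Friedel–Crafts hydroxyalkylation without control of absolute configuration. This gives 14 together with its (2S,8R,9R) diastereomer F2. Because the flavan centre is fixed these are diastereomers and are separated by preparative HPLC, which also removes any C6-annulated regioisomer. The route is rejoined at 14.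

Second, step 7. The Lewis acid may dehydrate the tertiary benzylic alcohol to the benzofuran or open the benzylic ether of ring B. The fallback moves the demethylation to a robust early intermediate and carries a neutral-cleavable allyl group; it sets out from 3. BCl3 in CH2Cl2 at −78 °C gives 2,2-dichloro-1-(2-hydroxy-4,6-dimethoxyphenyl)ethan-1-one F3. Allyl bromide and K2CO3 give 1-[2-(allyloxy)-4,6-dimethoxyphenyl]-2,2-dichloroethan-1-one F4. Darzens condensation with 4 under the step 2 conditions passes through the allyloxy chloro-epoxide F5 to 1-[2-(allyloxy)-4,6-dimethoxyphenyl]-3-chloro-3-(4-methoxyphenyl)propane-1,2-dione F6. Annulation with 12 under the step 6 conditions passes through the allyloxy chlorohydrin F7 to the 2-allyloxy analogue of 14, F8. Pd(PPh3)4 (5 mol %) and morpholine in THF remove the allyl group and the route is rejoined at 15.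

Third, step 2. The α-chloro epoxide may not rearrange cleanly and the chloro-diketone is labile. The fallback builds the diketone first and chlorinates last; it sets out from 1. Oxalyl chloride without catalyst gives 2-oxo-2-(2,4,6-trimethoxyphenyl)acetyl chloride F9. Negishi acylation with commercial 4-methoxybenzylzinc chloride and Pd(PPh3)4 (2 mol %) gives 3-(4-methoxyphenyl)-1-(2,4,6-trimethoxyphenyl)propane-1,2-dione F10, mainly as its enol. N-chlorosuccinimide chlorinates the enol carbon and the route is rejoined at 6.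

**Further compounds**

F1 | step 6 | (2S)-7-[1-(4-methoxyphenyl)-2,3-dioxo-3-(2,4,6-trimethoxyphenyl)propoxy]-2-(4-methoxyphenyl)chroman-5-ol (epimers at the ether carbon) | COc1ccc([C@@H]2CCc3c(O)cc(OC(c4ccc(OC)cc4)C(=O)C(=O)c4c(OC)cc(OC)cc4OC)cc3O2)cc1
F2 | step 6 | [(2S,8R,9R)-5,9-dihydroxy-2,8-bis(4-methoxyphenyl)-3,4,8,9-tetrahydro-2H-furo[2,3-h]chromen-9-yl](2,4,6-trimethoxyphenyl)methanone | COc1ccc([C@@H]2CCc3c(O)cc4O[C@H](c5ccc(OC)cc5)[C@@](O)(C(=O)c5c(OC)cc(OC)cc5OC)c4c3O2)cc1
F3 | step 7 | 2,2-dichloro-1-(2-hydroxy-4,6-dimethoxyphenyl)ethan-1-one | COc1cc(O)c(C(=O)C(Cl)Cl)c(OC)c1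
F4 | step 7 | 1-[2-(allyloxy)-4,6-dimethoxyphenyl]-2,2-dichloroethan-1-one | C=CCOc1cc(OC)cc(OC)c1C(=O)C(Cl)Cl
F5 | step 7 | [2-(allyloxy)-4,6-dimethoxyphenyl][2-chloro-3-(4-methoxyphenyl)oxiran-2-yl]methanone (racemic, not isolated) | COc1ccc(C2OC2(Cl)C(=O)c2c(OCC=C)cc(OC)cc2OC)cc1
F6 | step 7 | 1-[2-(allyloxy)-4,6-dimethoxyphenyl]-3-chloro-3-(4-methoxyphenyl)propane-1,2-dione (racemic) | COc1ccc(C(Cl)C(=O)C(=O)c2c(OCC=C)cc(OC)cc2OC)cc1
F7 | step 7 | (2R)-1-[2-(allyloxy)-4,6-dimethoxyphenyl]-3-chloro-2-[(2S)-5,7-dihydroxy-2-(4-methoxyphenyl)chroman-8-yl]-2-hydroxy-3-(4-methoxyphenyl)propan-1-one (C3 epimers, not isolated) | COc1ccc([C@@H]2CCc3c(O)cc(O)c(c3O2)[C@](O)(C(Cl)c2ccc(OC)cc2)C(=O)c2c(OCC=C)cc(OC)cc2OC)cc1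
F8 | step 7 | [2-(allyloxy)-4,6-dimethoxyphenyl][(2S,8S,9S)-5,9-dihydroxy-2,8-bis(4-methoxyphenyl)-3,4,8,9-tetrahydro-2H-furo[2,3-h]chromen-9-yl]methanone | COc1ccc([C@@H]2CCc3c(O)cc4O[C@@H](c5ccc(OC)cc5)[C@](O)(C(=O)c5c(OCC=C)cc(OC)cc5OC)c4c3O2)cc1
F9 | step 2 | 2-oxo-2-(2,4,6-trimethoxyphenyl)acetyl chloride | COc1cc(OC)c(C(=O)C(Cl)=O)c(OC)c1
F10 | step 2 | 3-(4-methoxyphenyl)-1-(2,4,6-trimethoxyphenyl)propane-1,2-dione | COc1ccc(CC(=O)C(=O)c2c(OC)cc(OC)cc2OC)cc1
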